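**Plan**
- Backwards, the styrylpyrone is opened at O1'–C2' and cut at C3'–C4' and C5'–C6' (arylacetic ester + acetyl + 4-methoxycinnamoyl), and the formyl group is traced back to a methyl ester on C2.
- Central cut: C1–C3' and C2–C(formyl) are removed together as dimethyl malonate from an aryne spanning C1–C2. The enabling feature is that the carbon substituents on C1 and C2 stand in a row with the C3 oxygen, the 1,2,3-pattern a 3-methoxyaryne returns with a malonate, and C1 can carry the hydrogen lost on aryne formation.
- The benzene ring is cut into a cyclohexane-fused 3-bromo-2-pyrone (future C1, C2, C4a, C8a) and 1,1,2-trimethoxyethene (C3, C4 with their oxygens); the pyrone goes back to formylated carvomenthone.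
- Forwards: carvone ring, then fused 2-pyrone, then benzene ring (Diels–Alder, loss of CO2 and MeOH), then aryne insertion (no ring), then the styrylpyrone ring last, followed by ester-to-aldehyde adjustment and demethylation.
- Stereochemistry: C8 is the carvone centre (S in carvone, R in the tetralin only through a change of priorities); C5 is set trans to it by equilibration of the α-methyl ketone; the E alkene comes with 4-methoxycinnamic acid.

Key step: step 6

Numbering: tetralin C1 (pyrone), C2 (CHO), C3 and C4 (oxygens), C5 (methyl), C8 (isopropyl); pyrone atoms primed; compounds 10 to 22 are named with these locants.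
Assumption: 1,1,2-trimethoxyethene (7) is treated as a purchasable ketene acetal.
Assumption: the target does not define the configuration of the hindered C1–C3' axis, so rotamers about it are left unassigned from 19 onwards.
Building blocks that carry a compound number are listed under Reactants only.

Step 1
Reactants: 1 (S)-(+)-carvone
Product: 2 (2S,5S)-2-methyl-5-(propan-2-yl)cyclohexan-1-one (trans-carvomenthone)
Conditions: H2 (1 atm), Pd/C, EtOAc, rt; then NaOMe (cat.), MeOH, rt; chromatography
Reagents that add atoms: none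
Why: Catalytic hydrogenation should saturate both C=C bonds without touching the isopropyl-bearing centre taken from carvone, and the new α-methyl centre is set by thermodynamic epimerisation through the enolate, which should favour the diequatorial trans ketone (2S).

Step 2
Reactants: 2 (2S,5S)-2-methyl-5-(propan-2-yl)cyclohexan-1-one
Product: 3 (2Z,3R,6S)-2-(hydroxymethylidene)-6-methyl-3-(propan-2-yl)cyclohexan-1-one
Conditions: NaH, HCO2Et, EtOH (cat.), THF, 0 °C → rt; dilute aq. HCl
Reagents that add atoms: ethyl formate, CCOC=O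
Why: Crossed Claisen formylation is driven by formation of the β-ketoaldehyde enolate, which is possible only at the α-methylene carbon, so the formyl carbon (future C1) should enter next to the isopropyl-bearing carbon while the α-methyl centre keeps its trans setting.

Step 3
Reactants: 3 (2Z,3R,6S)-2-(hydroxymethylidene)-6-methyl-3-(propan-2-yl)cyclohexan-1-one
Product: 5 (5R,8S)-8-methyl-5-(propan-2-yl)-5,6,7,8-tetrahydro-2H-chromen-2-one, via keto enoate 4 (not isolated)
Conditions: Ph3P=CHCO2Me, PhMe, 80 °C; then TsOH·H2O (cat.), 110 °C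
Reagents that add atoms: methyl (triphenylphosphoranylidene)acetate, COC(=O)C=P(c1ccccc1)(c1ccccc1)c1ccccc1
Why: Wittig olefination of the formyl tautomer by the stabilised ylide gives δ-keto enoate 4, and under acid its dienol is protonated at the ester carbonyl so that the C2–C3 bond can rotate and the enol oxygen closes the 2-pyrone by enol lactonisation with loss of methanol.

Step 4
Reactants: 5 (5R,8S)-8-methyl-5-(propan-2-yl)-5,6,7,8-tetrahydro-2H-chromen-2-one
Product: 6 (5R,8S)-3-bromo-8-methyl-5-(propan-2-yl)-5,6,7,8-tetrahydro-2H-chromen-2-one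
Conditions: N-bromosuccinimide, DMF, 0 °C → rt, dark
Reagents that add atoms: N-bromosuccinimide, O=C1CCC(=O)N1Br
Why: Electrophilic bromination of the cyclic dienol ether should go to C3, the only nucleophilic diene position that carries hydrogen because the other (C4a) is blocked by the ring fusion, while polar dark conditions suppress radical allylic bromination.

Step 5
Reactants: 6 (5R,8S)-3-bromo-8-methyl-5-(propan-2-yl)-5,6,7,8-tetrahydro-2H-chromen-2-one; 7 1,1,2-trimethoxyethene
Product: 10 (5S,8R)-2-bromo-3,4-dimethoxy-5-methyl-8-(propan-2-yl)-5,6,7,8-tetrahydronaphthalene, via bridged lactone 8 (not isolated), via trimethoxy diene 9 (not isolated)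
Conditions: 7 (4 equiv), mesitylene, 150 °C, sealed tube
Reagents that add atoms: none
Why: Inverse-electron-demand Diels–Alder addition of the ketene acetal across C3 and C8a of the bromopyrone, retro-Diels–Alder loss of CO2 from 8 and thermal 1,2-elimination of methanol from 9 should give the bromoveratrole ring; either orientation of the dienophile ends in the same arene, and the transient sp3 centres vanish on aromatisation.

Step 6
Reactants: 10 (5S,8R)-2-bromo-3,4-dimethoxy-5-methyl-8-(propan-2-yl)-5,6,7,8-tetrahydronaphthalene; 11 dimethyl malonate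
Product: 13 methyl (5S,8R)-3,4-dimethoxy-1-(2-methoxy-2-oxoethyl)-5-methyl-8-(propan-2-yl)-5,6,7,8-tetrahydronaphthalene-2-carboxylate (homophthalate diester), via aryne 12 (not isolated)
Conditions: 2,2,6,6-tetramethylpiperidine, n-BuLi, THF, −78 °C (LiTMP, 4 equiv); 11 (2 equiv), −78 °C; then 10, −78 °C → rt; dilute aq. HCl
Reagents that add atoms: none
Why: LiTMP removes H1, the only aromatic hydrogen and the one next to bromine, and loss of LiBr gives aryne 12 across C1–C2. The carbon of lithiated dimethyl malonate adds to C1, the resulting C2 aryl anion attacks a malonate ester carbonyl in a 4-exo-trig closure to a transient benzocyclobutenoxide, and this four-membered ring fragments to the arylacetate enolate, so that C1–CH2 and C2–C(=O)OMe form by net insertion into a malonate C–C bond without any lasting ring or new stereocentre. The closest known reaction type is the acyl-alkylation of arynes by malonates and β-keto esters (aryne σ-bond insertion), which is also practised with bromoarenes and lithium amides to make homophthalates. The selectivity needed is regiochemical: the inductively withdrawing C3 methoxy group distorts the aryne so that C1 is the electrophilic terminus and the charge develops at C2 beside oxygen, the normal behaviour of 3-alkoxyarynes. Attack at C1 occurs in the ring plane, where the trans isopropyl group, pseudoaxial to avoid peri strain, leaves only the C8 hydrogen in the way, so the steric bias should not overturn the electronic one. An excess of the hindered amide base and of the malonate should suppress amine addition to the aryne and a second arylation of the product enolate.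

Step 7
Reactants: 13 homophthalate diester
Product: 14 methyl 2-[(5S,8R)-3,4-dimethoxy-2-(methoxycarbonyl)-5-methyl-8-(propan-2-yl)-5,6,7,8-tetrahydronaphthalen-1-yl]-3-oxobutanoate
Conditions: LiN(SiMe3)2 (2.2 equiv), THF, −78 °C; 1-acetylimidazole, −78 → 0 °C; dilute aq. HCl
Reagents that add atoms: 1-acetylimidazole, CC(=O)n1ccnc1
Why: Claisen-type C-acylation of the arylacetate lithium enolate (the only enolisable site) by an acyl imidazole should give the β-keto ester, the second equivalent of base holding it as its enolate and the twisted, doubly ortho-flanked benzoate staying inert; the new α-centre is configurationally labile and is erased in step 9.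

Step 8
Reactants: 15 (E)-4-methoxycinnamic acid
Product: 17 (2E)-N-methoxy-3-(4-methoxyphenyl)-N-methylprop-2-enamide, via acyl imidazolide 16 (not isolated)
Conditions: 1,1'-carbonyldiimidazole, CH2Cl2, rt; then MeNHOMe·HCl, rt
Reagents that add atoms: N,O-dimethylhydroxylamine hydrochloride, CNOC.Cl; 1,1'-carbonyldiimidazole, O=C(n1ccnc1)n1ccnc1 (its imidazole is carried only by 16)
Why: Activation of the acid as its acyl imidazolide and aminolysis (amide coupling) should give the Weinreb amide without touching the E alkene.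

Step 9
Reactants: 14 aryl acetoacetate; 17 Weinreb amide
Product: 19 methyl (5S,8R)-1-{4-hydroxy-6-[(E)-2-(4-methoxyphenyl)ethenyl]-2-oxo-2H-pyran-3-yl}-3,4-dimethoxy-5-methyl-8-(propan-2-yl)-5,6,7,8-tetrahydronaphthalene-2-carboxylate, via diketo ester 18 (not isolated)
Conditions: LiN(iPr)2 (2.3 equiv), THF, −78 → 0 °C; 17, −78 → 0 °C; dilute aq. HCl; crude 18, DBU, PhMe, 80 °C
Reagents that add atoms: none
Why: γ-Acylation of the β-keto ester dianion by the Weinreb amide (stable chelate, no over-addition, 1,2-attack favoured on the electron-rich cinnamoyl unit) gives the 3,5-dioxo ester, and base-mediated enol lactonisation onto the aliphatic ester closes the 4-hydroxy-2-pyrone with loss of methanol, whereas Dieckmann closure onto the hindered benzoate would force a bay-region clash with C8.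

Step 10
Reactants: 19 pyrone benzoate
Product: 20 4-hydroxy-3-[(5S,8R)-2-(hydroxymethyl)-3,4-dimethoxy-5-methyl-8-(propan-2-yl)-5,6,7,8-tetrahydronaphthalen-1-yl]-6-[(E)-2-(4-methoxyphenyl)ethenyl]-2H-pyran-2-one
Conditions: iBu2AlH (5 equiv), THF, −78 → 0 °C; aq. KNaC4H4O6
Reagents that add atoms: none
Why: The first equivalent of hydride deprotonates the acidic 4-hydroxy-2-pyrone to an aluminium pyronolate, a vinylogous carboxylate that should resist hydride, so that ester reduction by the aluminium hydride is confined to the benzoate and gives the benzylic alcohol.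

Step 11
Reactants: 20 hydroxymethyl pyrone
Product: 21 (5S,8R)-1-{4-hydroxy-6-[(E)-2-(4-methoxyphenyl)ethenyl]-2-oxo-2H-pyran-3-yl}-3,4-dimethoxy-5-methyl-8-(propan-2-yl)-5,6,7,8-tetrahydronaphthalene-2-carbaldehyde
Conditions: MnO2 (activated, excess), CH2Cl2, rt, dark
Reagents that add atoms: none
Why: Heterogeneous MnO2 oxidation is selective for benzylic alcohols and should stop at the aldehyde while the pyrone, the styrene and the aryl ethers are left alone.

Step 12
Reactants: 21 trimethyl ether aldehyde
Product: 22 heimiomycin A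
Conditions: BBr3 (8 equiv), CH2Cl2, −78 → 0 °C; then MeOH, H2O
Reagents that add atoms: none
Why: Lewis-acid ether cleavage by BBr3 should remove all three aryl methyl groups (the one beside the aldehyde fastest through chelation) and leave the aldehyde, the pyrone, the E alkene and both benzylic stereocentres untouched.

**Compound list**
1 | (S)-(+)-carvone | CC(=C)[C@H]1CC=C(C)C(=O)C1 | starting material
2 | (2S,5S)-2-methyl-5-(propan-2-yl)cyclohexan-1-one | CC(C)[C@H]1CC[C@H](C)C(=O)C1 | intermediate
3 | (2Z,3R,6S)-2-(hydroxymethylidene)-6-methyl-3-(propan-2-yl)cyclohexan-1-one | CC(C)[C@H]1CC[C@H](C)C(=O)/C1=C\O | intermediate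
4 | methyl (2E)-3-[(3S,6R)-3-methyl-2-oxo-6-(propan-2-yl)cyclohexyl]prop-2-enoate (ring C1 unassigned) | CC(C)[C@H]1CC[C@H](C)C(=O)C1/C=C/C(=O)OC | intermediate (not isolated)
5 | (5R,8S)-8-methyl-5-(propan-2-yl)-5,6,7,8-tetrahydro-2H-chromen-2-one | CC(C)[C@H]1CC[C@H](C)c2oc(=O)ccc21 | intermediate
6 | (5R,8S)-3-bromo-8-methyl-5-(propan-2-yl)-5,6,7,8-tetrahydro-2H-chromen-2-one | CC(C)[C@H]1CC[C@H](C)c2oc(=O)c(Br)cc21 | intermediate
7 | 1,1,2-trimethoxyethene | COC=C(OC)OC | starting material
8 | bridged lactone: 2-oxabicyclo[2.2.2]oct-7-en-3-one adduct, Br on the bridgehead next to C(OMe)2, CH(OMe) next to the oxygen-bearing bridgehead, carbocycle fused across that bridgehead and the alkene (new centres unassigned) | CC(C)[C@H]1CC[C@H](C)C23OC(=O)C(Br)(C=C12)C(OC)(OC)C3OC | intermediate (not isolated)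
9 | (5S,8R)-2-bromo-3,3,4-trimethoxy-5-methyl-8-(propan-2-yl)-3,4,5,6,7,8-hexahydronaphthalene (C4 unassigned) | CC(C)[C@H]1CC[C@H](C)C2=C1C=C(Br)C(OC)(OC)C2OC | intermediate (not isolated)
10 | (5S,8R)-2-bromo-3,4-dimethoxy-5-methyl-8-(propan-2-yl)-5,6,7,8-tetrahydronaphthalene | CC(C)[C@H]1CC[C@H](C)c2c(OC)c(OC)c(Br)cc21 | intermediate
11 | dimethyl malonate | COC(=O)CC(=O)OC | starting material
12 | (5S,8R)-1,2-didehydro-3,4-dimethoxy-5-methyl-8-(propan-2-yl)-5,6,7,8-tetrahydronaphthalene (aryne) | CC(C)[C@H]1CC[C@H](C)C2=C1C#CC(OC)=C2OC | intermediate (not isolated)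
13 | methyl (5S,8R)-3,4-dimethoxy-1-(2-methoxy-2-oxoethyl)-5-methyl-8-(propan-2-yl)-5,6,7,8-tetrahydronaphthalene-2-carboxylate | CC(C)[C@H]1CC[C@H](C)c2c(OC)c(OC)c(C(=O)OC)c(CC(=O)OC)c21 | intermediate
14 | methyl 2-[(5S,8R)-3,4-dimethoxy-2-(methoxycarbonyl)-5-methyl-8-(propan-2-yl)-5,6,7,8-tetrahydronaphthalen-1-yl]-3-oxobutanoate (labile α-centre unassigned) | CC(C)[C@H]1CC[C@H](C)c2c(OC)c(OC)c(C(=O)OC)c(C(C(C)=O)C(=O)OC)c21 | intermediate
15 | (E)-4-methoxycinnamic acid | COc1ccc(/C=C/C(=O)O)cc1 | starting material
16 | (2E)-1-(1H-imidazol-1-yl)-3-(4-methoxyphenyl)prop-2-en-1-one | COc1ccc(/C=C/C(=O)n2ccnc2)cc1 | intermediate (not isolated)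
17 | (2E)-N-methoxy-3-(4-methoxyphenyl)-N-methylprop-2-enamide | COc1ccc(/C=C/C(=O)N(C)OC)cc1 | intermediate
18 | methyl (6E)-2-[(5S,8R)-3,4-dimethoxy-2-(methoxycarbonyl)-5-methyl-8-(propan-2-yl)-5,6,7,8-tetrahydronaphthalen-1-yl]-7-(4-methoxyphenyl)-3,5-dioxohept-6-enoate (C2 unassigned) | CC(C)[C@H]1CC[C@H](C)c2c(OC)c(OC)c(C(=O)OC)c(C(C(=O)OC)C(=O)CC(=O)/C=C/c3ccc(OC)cc3)c21 | intermediate (not isolated)
19 | methyl (5S,8R)-1-{4-hydroxy-6-[(E)-2-(4-methoxyphenyl)ethenyl]-2-oxo-2H-pyran-3-yl}-3,4-dimethoxy-5-methyl-8-(propan-2-yl)-5,6,7,8-tetrahydronaphthalene-2-carboxylate | CC(C)[C@H]1CC[C@H](C)c2c(OC)c(OC)c(C(=O)OC)c(-c3c(O)cc(/C=C/c4ccc(OC)cc4)oc3=O)c21 | intermediate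
20 | 4-hydroxy-3-[(5S,8R)-2-(hydroxymethyl)-3,4-dimethoxy-5-methyl-8-(propan-2-yl)-5,6,7,8-tetrahydronaphthalen-1-yl]-6-[(E)-2-(4-methoxyphenyl)ethenyl]-2H-pyran-2-one | CC(C)[C@H]1CC[C@H](C)c2c(OC)c(OC)c(CO)c(-c3c(O)cc(/C=C/c4ccc(OC)cc4)oc3=O)c21 | intermediate
21 | (5S,8R)-1-{4-hydroxy-6-[(E)-2-(4-methoxyphenyl)ethenyl]-2-oxo-2H-pyran-3-yl}-3,4-dimethoxy-5-methyl-8-(propan-2-yl)-5,6,7,8-tetrahydronaphthalene-2-carbaldehyde | CC(C)[C@H]1CC[C@H](C)c2c(OC)c(OC)c(C=O)c(-c3c(O)cc(/C=C/c4ccc(OC)cc4)oc3=O)c21 | intermediate
22 | heimiomycin A, (5S,8R)-3,4-dihydroxy-1-{4-hydroxy-6-[(E)-2-(4-hydroxyphenyl)ethenyl]-2-oxo-2H-pyran-3-yl}-5-methyl-8-(propan-2-yl)-5,6,7,8-tetrahydronaphthalene-2-carbaldehyde | CC(C)[C@H]1CC[C@H](C)c2c(O)c(O)c(C=O)c(-c3c(O)cc(/C=C/c4ccc(O)cc4)oc3=O)c21 | target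

**Count**
Total steps: 12. Longest linear sequence: 11 (steps 1 to 7 and 9 to 12, from 1); step 8 is a one-step branch.

**Steps most likely to fail**

Step 5. The cycloaddition may stall: the bromopyrone has no strong acceptor on C3 and reacts at a fully substituted diene terminus, so thermal decomposition of the ketene acetal can outpace bond formation. The fallback sets out from 3 and comes back at 10. Knoevenagel condensation of 3 with dimethyl malonate 11 (piperidine, AcOH, PhMe, reflux) should give alkylidene malonate F1, which lactonises in the same pot to ester pyrone F2, the strongly activated diene class for ketene acetal cycloadditions. Heating F2 with 7 (PhMe, 130 °C) should lead through bridged lactone F3 and diene F4 to benzoate F5. Saponification (KOH, MeOH/H2O, reflux) gives acid F6, and ipso-bromodecarboxylation of this ortho-methoxybenzoic acid (Bu4NBr3, K3PO4, MeCN, 100 °C) returns 10.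

Step 6. Regiocontrol may be lost, with the enolate adding at C2 under steric pressure from the peri position; alternatively the hindered base may fail to reach H1, or the aryl anion may be protonated before the 4-exo closure, so that plain α-arylation results. The fallback sets out from 10 and comes back at 13 without an aryne. Bromine–lithium exchange (n-BuLi, THF, −78 °C) and methyl chloroformate give benzoate F5. Electrophilic bromination at the single free position C1, para to the C4 methoxy group (N-bromosuccinimide, MeCN), gives bromo benzoate F7. Negishi-type coupling with the Reformatsky reagent BrZnCH2CO2Me (Pd2(dba)3, P(tBu)3, THF, 60 °C) then installs the acetate arm and gives 13.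

Step 10. Chemoselectivity may fail through hydride attack on the pyrone carbonyl or conjugate reduction along the styrylpyrone before the twisted benzoate is consumed. The fallback sets out from 13 and comes back at 20 by reducing before the pyrone exists. Selective saponification of the unhindered aliphatic ester (LiOH, THF/H2O, 0 °C) gives half-acid F8. LiBHEt3 (THF, 0 °C → rt) reduces the benzoate while the carboxylate is inert and gives hydroxy acid F9, which closes on acidification (TsOH cat.) to isochromanone F10. C-Acetylation (LiN(SiMe3)2, 1-acetylimidazole) gives acetyl lactone F11, and dianion acylation with 17 (LiN(iPr)2, 2.3 equiv) gives diketo lactone F12. With DBU the distal enol oxygen should open the lactone to the pyronolate and free the benzylic alcohol, which is 20.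

**Further compounds**
F1 | step 5 | dimethyl 2-{[(3S,6R)-3-methyl-2-oxo-6-(propan-2-yl)cyclohexyl]methylidene}propanedioate (ring C1 unassigned) | CC(C)[C@H]1CC[C@H](C)C(=O)C1C=C(C(=O)OC)C(=O)OC
F2 | step 5 | methyl (5R,8S)-8-methyl-2-oxo-5-(propan-2-yl)-5,6,7,8-tetrahydro-2H-chromene-3-carboxylate | CC(C)[C@H]1CC[C@H](C)c2oc(=O)c(C(=O)OC)cc21
F3 | step 5 | bridged lactone adduct of F2 and 7, ester on the bridgehead next to C(OMe)2 (new centres unassigned) | CC(C)[C@H]1CC[C@H](C)C23OC(=O)C(C(=O)OC)(C=C12)C(OC)(OC)C3OC
F4 | step 5 | methyl (5S,8R)-3,3,4-trimethoxy-5-methyl-8-(propan-2-yl)-3,4,5,6,7,8-hexahydronaphthalene-2-carboxylate (C4 unassigned) | CC(C)[C@H]1CC[C@H](C)C2=C1C=C(C(=O)OC)C(OC)(OC)C2OC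
F5 | step 5 | methyl (5S,8R)-3,4-dimethoxy-5-methyl-8-(propan-2-yl)-5,6,7,8-tetrahydronaphthalene-2-carboxylate | CC(C)[C@H]1CC[C@H](C)c2c(OC)c(OC)c(C(=O)OC)cc21
F6 | step 5 | (5S,8R)-3,4-dimethoxy-5-methyl-8-(propan-2-yl)-5,6,7,8-tetrahydronaphthalene-2-carboxylic acid | CC(C)[C@H]1CC[C@H](C)c2c(OC)c(OC)c(C(=O)O)cc21
F7 | step 6 | methyl (5S,8R)-1-bromo-3,4-dimethoxy-5-methyl-8-(propan-2-yl)-5,6,7,8-tetrahydronaphthalene-2-carboxylate | CC(C)[C@H]1CC[C@H](C)c2c(OC)c(OC)c(C(=O)OC)c(Br)c21
F8 | step 10 | 2-[(5S,8R)-3,4-dimethoxy-2-(methoxycarbonyl)-5-methyl-8-(propan-2-yl)-5,6,7,8-tetrahydronaphthalen-1-yl]acetic acid | CC(C)[C@H]1CC[C@H](C)c2c(OC)c(OC)c(C(=O)OC)c(CC(=O)O)c21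
F9 | step 10 | 2-[(5S,8R)-2-(hydroxymethyl)-3,4-dimethoxy-5-methyl-8-(propan-2-yl)-5,6,7,8-tetrahydronaphthalen-1-yl]acetic acid | CC(C)[C@H]1CC[C@H](C)c2c(OC)c(OC)c(CO)c(CC(=O)O)c21
F10 | step 10 | tricyclic isochroman-3-one, the lactone of F9 (C2–CH2–O–C(=O)–CH2–C1) | CC(C)[C@H]1CC[C@H](C)c2c(OC)c(OC)c3COC(=O)Cc3c21
F11 | step 10 | 4-acetyl derivative of isochromanone F10 (labile centre unassigned) | CC(C)[C@H]1CC[C@H](C)c2c(OC)c(OC)c3COC(=O)C(C(C)=O)c3c21
F12 | step 10 | 4-[(4E)-5-(4-methoxyphenyl)-3-oxopent-4-enoyl] derivative of isochromanone F10 (labile centre unassigned) | CC(C)[C@H]1CC[C@H](C)c2c(OC)c(OC)c3COC(=O)C(C(=O)CC(=O)/C=C/c4ccc(OC)cc4)c3c21
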